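**Plan**

1. Retrosynthesis: the two ester C–O bonds and the C–Cl bond are cut first, leading back to an indane-fused 3,4-dihydroisocoumarin whose lactone holds the C4 carbinol carbon and the C5 two-carbon arm. Then the arene bond C5–C6 is cut, then the sp2–sp2 bond C3a–C4, then the C6=C7 alkene and the C7–C7a bond.
2. Forward: the cyclopentane comes from 3,3-dimethylcyclopentanone and the δ-lactone from 5,6-dihydro-2H-pyran-2-one. Bromoformylation, olefination and Suzuki coupling join them into a triene, and the benzene ring closes last, between the two rings.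
3. Enabling feature: C5 and C6 are neighbours, C7 carries only H, the ring-fusion bond C7a–C3a can be a cyclopentene double bond held Z, and C4/C5 with their substituents map onto the α/β carbons of an unsaturated δ-lactone. A hexatriene (acrylate, cyclopentene, lactone alkene) therefore closes C5–C6 and is dehydrogenated to the arene.
4. After the ring: the C6 ester goes to acid, then alcohol. One thionyl chloride operation then gives the C5 chloroethyl arm, a C4 acid chloride (reduced to the carbinol) and a C6 benzylic chloride. The benzylic chloride is exchanged for butyrate by SN2, and the C4 carbinol is acetylated last.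
5. Stereochemistry: the target has no stereocentre. The only stereo-element of the route is the E-acrylate (Horner–Wadsworth–Emmons), and the two cis centres formed in the ring closure vanish on aromatization.

Key step: step 6

Remark on the chemistry: the target has no stereogenic centre or axis, so it is one achiral compound and no enantiocontrol is needed. Arene positions are given in the indane numbering of the target throughout (C4 acetoxymethyl, C5 2-chloroethyl, C6 butanoyloxymethyl, C7 H).

**Route**

Step 1
Reactants: 1 3,3-dimethylcyclopentanone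
Product: 3 2-bromo-4,4-dimethylcyclopent-1-ene-1-carbaldehyde, via bromovinyl iminium bromide 2 (not isolated)
Conditions: PBr3, DMF, CHCl3, 0 °C → rt; then ice–water
Reagents that add atoms: N,N-dimethylformamide CN(C)C=O; phosphorus tribromide BrP(Br)Br; water O
Why: In this Vilsmeier–Haack–Arnold bromoformylation the bromoiminium reagent should formylate the enol at C5, the α-carbon away from the quaternary centre (C2 is neopentyl), bromide replaces the activated oxygen, and hydrolysis of iminium 2 frees the aldehyde.

Step 2
Reactants: 3 2-bromo-4,4-dimethylcyclopent-1-ene-1-carbaldehyde; 4 triethyl phosphonoacetate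
Product: 5 ethyl (2E)-3-(2-bromo-4,4-dimethylcyclopent-1-en-1-yl)prop-2-enoate
Conditions: NaH, THF, 0 °C → rt
Reagents that add atoms: none
Why: The Horner–Wadsworth–Emmons reaction of a stabilized phosphonate anion with an aldehyde should give the E-enoate, and the anion attacks the formyl group rather than the bromine-bearing carbon.

Step 3
Reactants: 5 ethyl (2E)-3-(2-bromo-4,4-dimethylcyclopent-1-en-1-yl)prop-2-enoate
Product: 6 ethyl (2E)-3-[4,4-dimethyl-2-(4,4,5,5-tetramethyl-1,3,2-dioxaborolan-2-yl)cyclopent-1-en-1-yl]prop-2-enoate
Conditions: B2pin2, PdCl2(dppf) (3 mol %), KOAc, 1,4-dioxane, 80 °C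
Reagents that add atoms: bis(pinacolato)diboron CC1(C)OB(OC1(C)C)B1OC(C)(C)C(C)(C)O1
Why: In this Miyaura borylation the C–Br bond, activated as a vinylogous β-bromo enoate, should add readily to Pd(0), and the weak acetate base allows transmetalation with the diboron while suppressing Suzuki homocoupling.

Step 4
Reactants: 7 5,6-dihydro-2H-pyran-2-one
Product: 9 3-bromo-5,6-dihydro-2H-pyran-2-one, via trans-3,4-dibromotetrahydropyran-2-one 8 (not isolated)
Conditions: Br2, CH2Cl2, 0 °C → rt; then Et3N, 0 °C → rt
Reagents that add atoms: bromine BrBr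
Why: Anti addition of bromine to the enoate followed by amine-induced dehydrobromination (loss of the acidic α-H and the β-bromide) is the standard bromination–elimination route to an α-bromo enoate.

Step 5
Reactants: 6 ethyl (2E)-3-[4,4-dimethyl-2-(4,4,5,5-tetramethyl-1,3,2-dioxaborolan-2-yl)cyclopent-1-en-1-yl]prop-2-enoate; 9 3-bromo-5,6-dihydro-2H-pyran-2-one
Product: 10 ethyl (2E)-3-[4,4-dimethyl-2-(2-oxo-5,6-dihydro-2H-pyran-3-yl)cyclopent-1-en-1-yl]prop-2-enoate
Conditions: Pd(OAc)2 (5 mol %), SPhos (10 mol %), K3PO4, THF–H2O (10:1), 40 °C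
Reagents that add atoms: none
Why: In this Suzuki–Miyaura sp2–sp2 coupling the α-bromo enoate should undergo fast oxidative addition, and the bulky biarylphosphine should let the tetrasubstituted alkenyl boronate transmetalate at a temperature that spares the lactone, keeps both alkene geometries and lies below the onset of ring closure.

Step 6
Reactants: 10 ethyl (2E)-3-[4,4-dimethyl-2-(2-oxo-5,6-dihydro-2H-pyran-3-yl)cyclopent-1-en-1-yl]prop-2-enoate
Product: 12 ethyl 8,8-dimethyl-1-oxo-1,3,4,7,8,9-hexahydrocyclopenta[h]isochromene-5-carboxylate (indane-fused 3,4-dihydroisocoumarin with CO2Et at C6), via cis-cyclohexadiene ester 11 (not isolated)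
Conditions: 1,2-dichlorobenzene (degassed, 0.02 M), BHT (cat.), 150 °C; then DDQ (1.2 equiv), 60 °C
Reagents that add atoms: none
Why: Heating should populate the s-cis,s-cis conformer of the ring-locked hexatriene (acrylate C=C, cyclopentene C=C, lactone C3=C4), which undergoes thermal disrotatory 6π-electrocyclization to form the C5–C6 bond and give cyclohexa-1,3-diene 11; DDQ then removes the two new methine hydrogens by hydride abstraction and proton loss to give the benzene ring. The closest known reaction type is the thermal 6π-electrocyclization of 1,2-dialkenylcycloalkenes followed by quinone dehydrogenation. The six-membered carbocycle is closed in the pericyclic disrotatory mode, while the cyclopentene and lactone rings pass through unchanged. The two transient stereocentres (the carbons that become C5 and C6) are set cis by disrotation from termini whose hydrogens both point inward (E-acrylate from step 2, ring-fixed lactone alkene), and both are erased on aromatization. The step needs only the right triene geometry and a chemoselective dehydrogenation: the cyclopentene holds the central bond Z, no allylic hydrogen is placed for a competing 1,5- or 1,7-hydrogen shift, and a slight excess of DDQ at moderate temperature should react at the cyclohexadiene before the indane CH2 groups.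

Step 7
Reactants: 12 ethyl 8,8-dimethyl-1-oxo-1,3,4,7,8,9-hexahydrocyclopenta[h]isochromene-5-carboxylate
Product: 14 8,8-dimethyl-1-oxo-1,3,4,7,8,9-hexahydrocyclopenta[h]isochromene-5-carboxylic acid, via ring-opened hydroxy diacid 13 (not isolated)
Conditions: LiOH, THF–H2O, 40 °C; then 2 M HCl (pH 1), 40 °C
Reagents that add atoms: lithium hydroxide [Li+].[OH-]
Why: Saponification cleaves the ethyl ester and reversibly opens the lactone, and on acidification only the C4 carboxyl of 13 has the hydroxyethyl arm within reach, so acid-catalysed lactonization should restore the six-membered lactone and leave the C6 acid free.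

Step 8
Reactants: 14 8,8-dimethyl-1-oxo-1,3,4,7,8,9-hexahydrocyclopenta[h]isochromene-5-carboxylic acid
Product: 15 5-(hydroxymethyl)-8,8-dimethyl-4,7,8,9-tetrahydrocyclopenta[h]isochromen-1(3H)-one
Conditions: BH3·SMe2, THF, 0 °C → rt; then MeOH, aqueous work-up
Reagents that add atoms: none
Why: Chemoselective borane reduction is relied on here, since borane reduces a carboxylic acid through its acyloxyborane far faster than an aryl lactone, so only the C6 carboxyl should be taken to the carbinol.

Step 9
Reactants: 15 5-(hydroxymethyl)-8,8-dimethyl-4,7,8,9-tetrahydrocyclopenta[h]isochromen-1(3H)-one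
Product: 17 [5-(2-chloroethyl)-6-(chloromethyl)-2,2-dimethyl-2,3-dihydro-1H-inden-4-yl]methanol, via chloroethyl aroyl chloride 16 (not isolated)
Conditions: SOCl2 (neat), ZnCl2 (10 mol %), 75 °C; evaporate; then NaBH4, THF–DMF, −10 → 0 °C; aq. NH4Cl
Reagents that add atoms: thionyl chloride O=S(Cl)Cl
Why: Thionyl chloride should convert the benzylic alcohol to its chloride and, under Lewis acid catalysis, open the lactone by chloride attack at the O–CH2 carbon to the ω-chloroalkyl acid chloride (the known lactone to chloro acid chloride ring opening), and the following borohydride reduction takes an acyl chloride to the alcohol much faster than it touches a benzylic or alkyl chloride at low temperature.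

Step 10
Reactants: 17 [5-(2-chloroethyl)-6-(chloromethyl)-2,2-dimethyl-2,3-dihydro-1H-inden-4-yl]methanol
Product: 18 [5-(2-chloroethyl)-4-(hydroxymethyl)-2,2-dimethyl-2,3-dihydro-1H-inden-6-yl]methyl butanoate
Conditions: sodium butanoate, 15-crown-5 (cat.), DMF, 45 °C
Reagents that add atoms: sodium butanoate CCCC(=O)[O-].[Na+]
Why: In this SN2 carboxylate alkylation the benzylic chloride should be far more reactive than the primary alkyl chloride, and butanoate is too weak a base to eliminate HCl from the chloroethyl arm or to deprotonate the free carbinol.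

Step 11
Reactants: 18 [5-(2-chloroethyl)-4-(hydroxymethyl)-2,2-dimethyl-2,3-dihydro-1H-inden-6-yl]methyl butanoate
Product: 19 [4-(acetoxymethyl)-5-(2-chloroethyl)-2,2-dimethyl-2,3-dihydro-1H-inden-6-yl]methyl butanoate
Conditions: Ac2O, pyridine, DMAP (cat.), CH2Cl2, 0 °C → rt
Reagents that add atoms: acetic anhydride CC(=O)OC(C)=O
Why: DMAP-catalysed acetylation should esterify the one remaining, hindered primary benzylic alcohol, and the alkyl chloride and the butanoate are inert to these conditions.

**Compound list**

1 | 3,3-dimethylcyclopentanone | CC1(C)CCC(=O)C1 | starting material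
2 | N-[(2-bromo-4,4-dimethylcyclopent-1-en-1-yl)methylidene]-N-methylmethanaminium bromide | C[N+](C)=CC1=C(Br)CC(C)(C)C1.[Br-] | intermediate (not isolated)
3 | 2-bromo-4,4-dimethylcyclopent-1-ene-1-carbaldehyde | O=CC1=C(Br)CC(C)(C)C1 | intermediate
4 | triethyl phosphonoacetate | CCOC(=O)CP(=O)(OCC)OCC | starting material
5 | ethyl (2E)-3-(2-bromo-4,4-dimethylcyclopent-1-en-1-yl)prop-2-enoate | CCOC(=O)/C=C/C1=C(Br)CC(C)(C)C1 | intermediate
6 | ethyl (2E)-3-[4,4-dimethyl-2-(4,4,5,5-tetramethyl-1,3,2-dioxaborolan-2-yl)cyclopent-1-en-1-yl]prop-2-enoate | CCOC(=O)/C=C/C1=C(B2OC(C)(C)C(C)(C)O2)CC(C)(C)C1 | intermediate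
7 | 5,6-dihydro-2H-pyran-2-one | O=C1C=CCCO1 | starting material
8 | trans-3,4-dibromotetrahydro-2H-pyran-2-one (racemic) | O=C1OCC[C@H](Br)[C@H]1Br | intermediate (not isolated)
9 | 3-bromo-5,6-dihydro-2H-pyran-2-one | O=C1OCCC=C1Br | intermediate
10 | ethyl (2E)-3-[4,4-dimethyl-2-(2-oxo-5,6-dihydro-2H-pyran-3-yl)cyclopent-1-en-1-yl]prop-2-enoate | CCOC(=O)/C=C/C1=C(C2=CCCOC2=O)CC(C)(C)C1 | intermediate (key-step precursor)
11 | ethyl cis-8,8-dimethyl-1-oxo-1,3,4,4a,5,7,8,9-octahydrocyclopenta[h]isochromene-5-carboxylate (racemic, 4a-H and 5-H cis) | CCOC(=O)[C@@H]1C=C2CC(C)(C)CC2=C3C(=O)OCC[C@H]13 | intermediate (not isolated)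
12 | ethyl 8,8-dimethyl-1-oxo-1,3,4,7,8,9-hexahydrocyclopenta[h]isochromene-5-carboxylate | CCOC(=O)c1cc2c(c3c1CCOC3=O)CC(C)(C)C2 | intermediate (key-step product)
13 | 5-(2-hydroxyethyl)-2,2-dimethyl-2,3-dihydro-1H-indene-4,6-dicarboxylic acid (dilithium salt before acidification) | OCCc1c(C(=O)O)cc2c(c1C(=O)O)CC(C)(C)C2 | intermediate (not isolated)
14 | 8,8-dimethyl-1-oxo-1,3,4,7,8,9-hexahydrocyclopenta[h]isochromene-5-carboxylic acid | OC(=O)c1cc2c(c3c1CCOC3=O)CC(C)(C)C2 | intermediate
15 | 5-(hydroxymethyl)-8,8-dimethyl-4,7,8,9-tetrahydrocyclopenta[h]isochromen-1(3H)-one | OCc1cc2c(c3c1CCOC3=O)CC(C)(C)C2 | intermediate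
16 | 5-(2-chloroethyl)-6-(chloromethyl)-2,2-dimethyl-2,3-dihydro-1H-indene-4-carbonyl chloride | O=C(Cl)c1c(CCCl)c(CCl)cc2c1CC(C)(C)C2 | intermediate (not isolated)
17 | [5-(2-chloroethyl)-6-(chloromethyl)-2,2-dimethyl-2,3-dihydro-1H-inden-4-yl]methanol | OCc1c(CCCl)c(CCl)cc2c1CC(C)(C)C2 | intermediate
18 | [5-(2-chloroethyl)-4-(hydroxymethyl)-2,2-dimethyl-2,3-dihydro-1H-inden-6-yl]methyl butanoate | CCCC(=O)OCc1cc2c(c(CO)c1CCCl)CC(C)(C)C2 | intermediate
19 | [4-(acetoxymethyl)-5-(2-chloroethyl)-2,2-dimethyl-2,3-dihydro-1H-inden-6-yl]methyl butanoate (CNP0321917.0) | CCCC(=O)OCc1cc2c(c(COC(C)=O)c1CCCl)CC(C)(C)C2 | target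

**Step count and risks**

Total steps: 11. Longest linear sequence: 10 (steps 1–3 and 5–11); step 4 is a one-step branch that joins at step 5.

Steps most likely to fail:

Step 9. The alkyl C–O cleavage of the hindered aryl lactone may stall, or acid-promoted side reactions of the benzylic chloride (Friedel–Crafts alkylation) may take over. In the hydride stage the benzylic chloride may be over-reduced, or the new benzylic alkoxide may close onto the chloroethyl arm. The fallback separates ring opening, chlorination and reduction. It sets out from 15, which is opened with Me2AlN(OMe)Me (from AlMe3 and N,O-dimethylhydroxylamine hydrochloride, CH2Cl2) to 5-(2-hydroxyethyl)-6-(hydroxymethyl)-N-methoxy-N,2,2-trimethyl-2,3-dihydro-1H-indene-4-carboxamide F1. An Appel reaction (PPh3, CCl4, CH2Cl2) on both hydroxyls should then give 5-(2-chloroethyl)-6-(chloromethyl)-N-methoxy-N,2,2-trimethyl-2,3-dihydro-1H-indene-4-carboxamide F2. DIBAL-H at −78 °C reduces the Weinreb amide to 5-(2-chloroethyl)-6-(chloromethyl)-2,2-dimethyl-2,3-dihydro-1H-indene-4-carbaldehyde F3, and NaBH4 in MeOH at 0 °C takes the aldehyde to 17, where the route is rejoined.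

Step 5. Protodeboronation of the electron-poor, tetrasubstituted alkenyl boronate, and base-induced opening of or conjugate addition to the bromolactone, may outpace transmetalation. The fallback is a base-free Stille coupling that sets out from 5. Pd-catalysed stannylation with hexamethylditin (Pd(PPh3)4, toluene, 100 °C) should give ethyl (2E)-3-[4,4-dimethyl-2-(trimethylstannyl)cyclopent-1-en-1-yl]prop-2-enoate F4. F4 is then coupled with 9 under neutral conditions (Pd(PPh3)4, CuI, DMF, 50 °C) and comes back to the route at 10.

Step 6. Bringing the triene termini together across the cyclopentene may need temperatures at which the acrylate polymerizes or decomposes, and excess quinone may oxidize the indane CH2 groups. The fallback replaces ground-state closure by excited-state closure under oxidative (Mallory-type) conditions and sets out from 10. Irradiation at 365 nm in dilute toluene with iodine and propylene oxide should close the ring conrotatorily to ethyl trans-8,8-dimethyl-1-oxo-1,3,4,4a,5,7,8,9-octahydrocyclopenta[h]isochromene-5-carboxylate F5. Iodine dehydrogenates F5 in the same flask, so the sequence comes back at 12. E/Z scrambling of the acrylate under light is harmless, because every dihydro isomer aromatizes to the same arene.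

**Further compounds**

F1 | step 9 | 5-(2-hydroxyethyl)-6-(hydroxymethyl)-N-methoxy-N,2,2-trimethyl-2,3-dihydro-1H-indene-4-carboxamide | CON(C)C(=O)c1c(CCO)c(CO)cc2c1CC(C)(C)C2
F2 | step 9 | 5-(2-chloroethyl)-6-(chloromethyl)-N-methoxy-N,2,2-trimethyl-2,3-dihydro-1H-indene-4-carboxamide | CON(C)C(=O)c1c(CCCl)c(CCl)cc2c1CC(C)(C)C2
F3 | step 9 | 5-(2-chloroethyl)-6-(chloromethyl)-2,2-dimethyl-2,3-dihydro-1H-indene-4-carbaldehyde | O=Cc1c(CCCl)c(CCl)cc2c1CC(C)(C)C2
F4 | step 5 | ethyl (2E)-3-[4,4-dimethyl-2-(trimethylstannyl)cyclopent-1-en-1-yl]prop-2-enoate | CCOC(=O)/C=C/C1=C([Sn](C)(C)C)CC(C)(C)C1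
F5 | step 6 | ethyl trans-8,8-dimethyl-1-oxo-1,3,4,4a,5,7,8,9-octahydrocyclopenta[h]isochromene-5-carboxylate (racemic) | CCOC(=O)[C@@H]1C=C2CC(C)(C)CC2=C3C(=O)OCC[C@@H]13
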